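**Strategy.** The depside is cut at its aryl ester into two benzoates that carry the same pattern: carboxyl at C1, heptyl at C2, oxygens at C4 and C6, in ring A and in ring B alike. That pattern is the aromatised form of a 4-carboalkoxy-5-heptylcyclohexane-1,3-dione, so one Dieckmann closure supplies both rings. In the key step the acetyl methyl carbon of an acyclic keto diester attacks the remote ester carbonyl, forming the C4–C5 bond and the six-membered ring with all four substituents already placed. The precursor is dibenzyl 2-acetyl-3-heptylpentanedioate; benzyl esters replace methyl so that the ring B carboxyl can be freed at the end by hydrogenolysis without touching the depside ester.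

Key step: step 3

Remark: ring positions are numbered as in the benzoates (C1 carboxyl, C2 heptyl, C4 and C6 oxygen); compounds 5 and 6 are racemic, their stereocentres vanish in step 4 and the target has none; benzyl acetoacetate and benzyl dimethylphosphonoacetate are taken as purchasable.

**Route**

Step 1
Reactants: 1 octanal; 2 benzyl dimethylphosphonoacetate
Product: 3 benzyl (E)-dec-2-enoate
Conditions: NaH (1.05 equiv), THF, 0 °C to rt
Reagents that add atoms: none
Why: Horner–Wadsworth–Emmons olefination, in which the stabilised phosphonate carbanion adds to the aldehyde and the oxaphosphetane collapses to the E-enoate; the alkene geometry is immaterial because both isomers lead to the same Michael adduct.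

Step 2
Reactants: 3 benzyl (E)-dec-2-enoate; 4 benzyl acetoacetate (1.2 equiv)
Product: 5 dibenzyl 2-acetyl-3-heptylpentanedioate (racemic, diastereomer mixture)
Conditions: Cs2CO3 (0.2 equiv), DMF, rt to 40 °C; AcOH quench
Reagents that add atoms: none
Why: Michael addition, in which the enolate of 4 adds to C3 of the enoate and proton transfer from further 4 turns the cycle over, while carbonate is too weak to form the methyl ketone enolate, so the adduct should not cyclise prematurely; the two new stereocentres form without control and are both erased in step 4.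

Step 3
Reactants: 5 dibenzyl 2-acetyl-3-heptylpentanedioate
Product: 6 benzyl 2-heptyl-4,6-dioxocyclohexane-1-carboxylate (racemic, trans drawn, largely enolised)
Conditions: NaOCH2Ph (1.0 M in PhCH2OH, 1.5 equiv), THF, 65 °C; then cold 1 M HCl
Reagents that add atoms: none
Why: Dieckmann-type intramolecular Claisen condensation, in which benzyloxide reversibly forms the enolate of the acetyl methyl group, this carbon adds to the C5 ester carbonyl of the pentanedioate and benzyloxide is expelled, so that the C4–C5 ring bond and the cyclohexane-1,3-dione arise together. The closest known reaction type is the alkoxide-mediated cyclisation of delta-keto esters to dihydroresorcinols. The ring closes in a 6-(enolendo)-exo-trig mode. No stereocentre is created; the two inherited centres equilibrate towards trans through the enolisable C1 and both disappear on aromatisation, so the diastereomer mixture of 5 converges. The step needs site selectivity among the enolisable positions, and the substrate secures it because only the acetyl methyl carbanion reaches an ester through a six-membered transition state (every other pairing would give a four-membered ring), while the acidic C2–H of the pentanedioate holds the acetoacetate unit as its enolate and shields it from retro-Claisen cleavage. Deprotonation of the product, a vinylogous acid, makes the closure irreversible and drains any retro-Michael equilibrium, and the matched alkoxide makes ester exchange degenerate.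

Step 4
Reactants: 6 benzyl 2-heptyl-4,6-dioxocyclohexane-1-carboxylate
Product: 7 benzyl 2-heptyl-4,6-dihydroxybenzoate
Conditions: I2 (0.2 equiv), DMSO, 80 °C
Reagents that add atoms: none
Why: Iodine-catalysed oxidative aromatisation of a cyclohexane-1,3-dione (enol iodination, loss of HI and tautomerisation to the resorcinol, with DMSO re-oxidising HI to I2), driven by aromatisation and run with only catalytic acid so that the benzyl ester should survive.

Step 5
Reactants: 7 benzyl 2-heptyl-4,6-dihydroxybenzoate
Product: 8 benzyl 2-heptyl-6-hydroxy-4-methoxybenzoate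
Conditions: MeI (1.05 equiv), K2CO3 (1.1 equiv), acetone, rt to 40 °C
Reagents that add atoms: iodomethane, CI
Why: Williamson ether synthesis, selective because the C4 hydroxyl is the more acidic and freely accessible phenol whereas the C6 hydroxyl is held in a hydrogen bond to the ester carbonyl.

Step 6
Reactants: 8 benzyl 2-heptyl-6-hydroxy-4-methoxybenzoate
Product: 9 2-heptyl-6-hydroxy-4-methoxybenzoic acid
Conditions: H2 (1 atm), 10% Pd/C, EtOAc, rt
Reagents that add atoms: none
Why: Catalytic hydrogenolysis of the benzyl ester frees the doubly ortho-substituted acid at room temperature without a hydrolysis step, and nothing else in 8 is reducible under these conditions.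

Step 7
Reactants: 7 benzyl 2-heptyl-4,6-dihydroxybenzoate
Product: 10 benzyl 2-heptyl-6-hydroxy-4-(prop-2-en-1-yloxy)benzoate
Conditions: allyl bromide (1.05 equiv), K2CO3 (1.1 equiv), acetone, rt to 50 °C
Reagents that add atoms: allyl bromide, C=CCBr
Why: Williamson allylation with the same chelation-based site selectivity as in step 5 masks the C4 hydroxyl with a group that can later be removed without touching the benzyl ester.

Step 8
Reactants: 10 benzyl 2-heptyl-6-hydroxy-4-(prop-2-en-1-yloxy)benzoate
Product: 11 benzyl 2-heptyl-6-methoxy-4-(prop-2-en-1-yloxy)benzoate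
Conditions: MeI (3 equiv), K2CO3 (3 equiv), DMF, 50 °C
Reagents that add atoms: iodomethane, CI
Why: Williamson methylation under more forcing conditions (excess MeI, polar aprotic solvent) overcomes the hydrogen bond of the remaining C6 phenol, while the allyl ether and the hindered benzyl ester are inert to carbonate.

Step 9
Reactants: 11 benzyl 2-heptyl-6-methoxy-4-(prop-2-en-1-yloxy)benzoate
Product: 12 benzyl 2-heptyl-4-hydroxy-6-methoxybenzoate
Conditions: Pd(PPh3)4 (3 mol %), morpholine (5 equiv), THF, rt
Reagents that add atoms: none
Why: Tsuji–Trost deallylation, in which zerovalent palladium ionises the allyl aryl ether to a pi-allyl complex that morpholine captures, releasing the C4 phenol under neutral conditions that leave the benzyl ester and the methyl ether untouched.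

Step 10
Reactants: 9 2-heptyl-6-hydroxy-4-methoxybenzoic acid; 12 benzyl 2-heptyl-4-hydroxy-6-methoxybenzoate
Product: 14 benzyl 2-heptyl-4-[(2-heptyl-6-hydroxy-4-methoxybenzoyl)oxy]-6-methoxybenzoate, via mixed trifluoroacetic anhydride 13 (not isolated)
Conditions: (CF3CO)2O (4 equiv), toluene, rt; then aq. NaHCO3
Reagents that add atoms: none
Why: Mixed-anhydride esterification, in which the hindered acid is activated as its acyl trifluoroacetate and transfers the aroyl group to the only free phenol of 12, while the C6 hydroxyl of 9 is deactivated by its hydrogen bond to the carbonyl and any aryl trifluoroacetate is cleaved in the bicarbonate work-up.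

Step 11
Reactants: 14 benzyl 2-heptyl-4-[(2-heptyl-6-hydroxy-4-methoxybenzoyl)oxy]-6-methoxybenzoate
Product: 15 2-heptyl-4-[(2-heptyl-6-hydroxy-4-methoxybenzoyl)oxy]-6-methoxybenzoic acid (CNP0128141.0)
Conditions: H2 (1 atm), 10% Pd/C, EtOAc, rt
Reagents that add atoms: none
Why: Catalytic hydrogenolysis cleaves only the benzylic C–O bond of the benzyl ester, the depside aryl ester, the methyl ethers and the alkyl chains being inert, so the ring B acid is released in the last operation.

**Compound list**

1 | octanal | CCCCCCCC=O | starting material
2 | benzyl dimethylphosphonoacetate (benzyl 2-(dimethoxyphosphoryl)acetate) | COP(=O)(OC)CC(=O)OCc1ccccc1 | starting material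
3 | benzyl (E)-dec-2-enoate | CCCCCCC/C=C/C(=O)OCc1ccccc1 | intermediate
4 | benzyl acetoacetate (benzyl 3-oxobutanoate) | CC(=O)CC(=O)OCc1ccccc1 | starting material
5 | dibenzyl 2-acetyl-3-heptylpentanedioate (racemic, diastereomer mixture, one drawn) | O=C(OCc1ccccc1)C[C@@H](CCCCCCC)[C@@H](C(C)=O)C(=O)OCc1ccccc1 | intermediate
6 | benzyl 2-heptyl-4,6-dioxocyclohexane-1-carboxylate (racemic, trans drawn) | CCCCCCC[C@@H]1CC(=O)CC(=O)[C@H]1C(=O)OCc1ccccc1 | intermediate
7 | benzyl 2-heptyl-4,6-dihydroxybenzoate | CCCCCCCc1cc(O)cc(O)c1C(=O)OCc1ccccc1 | intermediate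
8 | benzyl 2-heptyl-6-hydroxy-4-methoxybenzoate | CCCCCCCc1cc(OC)cc(O)c1C(=O)OCc1ccccc1 | intermediate
9 | 2-heptyl-6-hydroxy-4-methoxybenzoic acid | CCCCCCCc1cc(OC)cc(O)c1C(=O)O | intermediate
10 | benzyl 2-heptyl-6-hydroxy-4-(prop-2-en-1-yloxy)benzoate | C=CCOc1cc(CCCCCCC)c(C(=O)OCc2ccccc2)c(O)c1 | intermediate
11 | benzyl 2-heptyl-6-methoxy-4-(prop-2-en-1-yloxy)benzoate | C=CCOc1cc(CCCCCCC)c(C(=O)OCc2ccccc2)c(OC)c1 | intermediate
12 | benzyl 2-heptyl-4-hydroxy-6-methoxybenzoate | CCCCCCCc1cc(O)cc(OC)c1C(=O)OCc1ccccc1 | intermediate
13 | 2-heptyl-6-hydroxy-4-methoxybenzoic trifluoroacetic anhydride | CCCCCCCc1cc(OC)cc(O)c1C(=O)OC(=O)C(F)(F)F | intermediate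
14 | benzyl 2-heptyl-4-[(2-heptyl-6-hydroxy-4-methoxybenzoyl)oxy]-6-methoxybenzoate | CCCCCCCc1cc(OC)cc(O)c1C(=O)Oc1cc(CCCCCCC)c(C(=O)OCc2ccccc2)c(OC)c1 | intermediate
15 | 2-heptyl-4-[(2-heptyl-6-hydroxy-4-methoxybenzoyl)oxy]-6-methoxybenzoic acid | CCCCCCCc1cc(OC)cc(O)c1C(=O)Oc1cc(CCCCCCC)c(C(=O)O)c(OC)c1 | target

**Step count and risks**

Total steps: 11. Longest linear sequence: 9 (steps 1, 2, 3, 4, 7, 8, 9, 10, 11).

Step 3. The closure may stall, or the adduct may fragment by retro-Michael cleavage faster than it cyclises under the equilibrating alkoxide. The fallback builds the same ring through a different bond, setting out from octanal 1. Wittig reaction of 1 with 1-(triphenylphosphoranylidene)propan-2-one in toluene at 80 °C should give (E)-undec-3-en-2-one F1. Treatment of F1 with dibenzyl malonate and NaOCH2Ph in PhCH2OH/THF at 65 °C should give the conjugate adduct dibenzyl 2-(2-oxoundecan-4-yl)propanedioate F2. In the same pot the methyl ketone carbon of F2 attacks one malonate ester, forming the C5–C6 bond in place of C4–C5, and the route is rejoined at 6.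

Step 4. The electron-rich resorcylate may be halogenated further as it forms, or the benzyl ester may be lost under the acid released, followed by decarboxylation. The fallback accepts ring halogenation and removes it afterwards, setting out from 6. Br2 (3 equiv) with NaOAc in AcOH at rt should aromatise and brominate both free ring positions, giving benzyl 3,5-dibromo-2-heptyl-4,6-dihydroxybenzoate F3. Both bromines are then removed reductively with HCO2Na and catalytic Pd(PPh3)4 in DMF at 80 °C, conditions that do not hydrogenolyse benzyl esters, and the route is rejoined at 7.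

Step 10. Acyl transfer from the doubly ortho-substituted acid may be slow, and the unprotected salicylic-type acid may self-acylate or acylate ring B at carbon. The fallback protects the phenol and changes the activation, setting out from 8. Benzylation (PhCH2Br, K2CO3, DMF, 60 °C) should give benzyl 6-(benzyloxy)-2-heptyl-4-methoxybenzoate F4. Saponification of the hindered ester (KOH, DMSO/H2O, 90 °C) should give 6-(benzyloxy)-2-heptyl-4-methoxybenzoic acid F5. Steglich esterification of F5 with 12 (DCC, catalytic DMAP, CH2Cl2, rt) should give benzyl 4-{[6-(benzyloxy)-2-heptyl-4-methoxybenzoyl]oxy}-2-heptyl-6-methoxybenzoate F6. Hydrogenolysis (H2, 10% Pd/C, EtOAc) removes both benzyl groups at once and rejoins the route at 15.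

**Further compounds**

F1 | step 3 | (E)-undec-3-en-2-one | CCCCCCC/C=C/C(C)=O
F2 | step 3 | dibenzyl 2-(2-oxoundecan-4-yl)propanedioate (racemic, one enantiomer drawn) | CCCCCCC[C@@H](CC(C)=O)C(C(=O)OCc1ccccc1)C(=O)OCc1ccccc1
F3 | step 4 | benzyl 3,5-dibromo-2-heptyl-4,6-dihydroxybenzoate | CCCCCCCc1c(Br)c(O)c(Br)c(O)c1C(=O)OCc1ccccc1
F4 | step 10 | benzyl 6-(benzyloxy)-2-heptyl-4-methoxybenzoate | CCCCCCCc1cc(OC)cc(OCc2ccccc2)c1C(=O)OCc1ccccc1
F5 | step 10 | 6-(benzyloxy)-2-heptyl-4-methoxybenzoic acid | CCCCCCCc1cc(OC)cc(OCc2ccccc2)c1C(=O)O
F6 | step 10 | benzyl 4-{[6-(benzyloxy)-2-heptyl-4-methoxybenzoyl]oxy}-2-heptyl-6-methoxybenzoate | CCCCCCCc1cc(OC)cc(OCc2ccccc2)c1C(=O)Oc1cc(CCCCCCC)c(C(=O)OCc2ccccc2)c(OC)c1
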